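## Retrosynthetic overview

1. α-Tocotrienol 10 comes from its acetate 9. The dihydropyran is the only ring built. It is closed last at C4–C4a by hydroboration and intramolecular B-alkyl Suzuki coupling. The arene is purchased.
2. Acetate 9 comes from the acyclic (R)-aryl tert-allyl ether 7. Its vinyl group is the latent C3–C4 unit, and the stereocentre is already in place.
3. Ether 7 comes from forming O1–C2 by an intermolecular Pd-catalysed asymmetric allylic O-alkylation of o-bromophenol 4 with all-E geranylgeranyl methyl carbonate 6. This one step sets C2 and brings in all 20 chain carbons with the three E-olefins.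
4. Phenol 4 comes from trimethylhydroquinone by diacetylation, steric mono-deacetylation and bromination. Carbonate 6 comes from geranylgeraniol.
5. Two disconnections are deliberately avoided: a preformed chiral chroman coupled to a farnesyl fragment, and acid condensation of the hydroquinone with a C20 allylic alcohol.

**Assumptions**
- The target is natural (2R,3'E,7'E)-α-tocotrienol. At C2 the CIP order is O > C3 > C1' > CH3, and the given SMILES reads as R.
- All-E geranylgeraniol is taken as commercial. Minor Z-isomers are removed by chromatography of 6.
- I cannot assign the sense of induction for this exact phenol/carbonate pair with certainty. The (R,R)-ligand is written. If the first run gives (S)-7, judged by chiral HPLC against natural material after conversion, the equally available (S,S)-ligand is used and nothing else changes.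

## Route

**Step 1**
- Reactants: 1, trimethylhydroquinone (2,3,5-trimethylbenzene-1,4-diol)
- Product: 2, 2,3,5-trimethyl-1,4-phenylene diacetate
- Conditions: Ac2O (2.5 equiv), pyridine, DMAP (cat.), CH2Cl2, 0 °C to rt
- Reagents that add atoms: acetic anhydride, CC(=O)OC(C)=O
- Why: This is exhaustive DMAP-catalysed O-acylation, and it also stops air oxidation to the quinone.

**Step 2**
- Reactants: 2
- Product: 3, 4-hydroxy-2,3,6-trimethylphenyl acetate (free OH next to the ring C–H; the acetate flanked by two methyls is kept)
- Conditions: K2CO3 (1.0 equiv), MeOH, −10 to 0 °C, Ar; AcOH quench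
- Reagents that add atoms: none
- Why: In this sterically controlled methanolysis (transesterification), the acetate with one ortho-methyl is cleaved much faster than the di-ortho-methyl one, and the resulting para-phenoxide deactivates the remaining ester.

**Step 3**
- Reactants: 3
- Product: 4, 3-bromo-4-hydroxy-2,5,6-trimethylphenyl acetate
- Conditions: NBS (1.02 equiv), MeCN, −10 to 0 °C, dark
- Reagents that add atoms: N-bromosuccinimide, O=C1CCC(=O)N1Br
- Why: Electrophilic aromatic bromination can only occur at the single open ring position, ortho to the free OH, and polar solvent in the dark suppresses benzylic bromination.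

**Step 4**
- Reactants: 5, (2E,6E,10E)-geranylgeraniol
- Product: 6, (2E,6E,10E)-geranylgeranyl methyl carbonate
- Conditions: ClCO2Me (1.3 equiv), pyridine, CH2Cl2, 0 °C
- Reagents that add atoms: methyl chloroformate, COC(=O)Cl
- Why: This is simple O-acylation under acid-free conditions, so olefin geometry is untouched.

**Step 5 (key step)**
- Reactants: 4, the bromophenol (1.0 equiv); 6, the carbonate (1.15 equiv)
- Product: 7, 3-bromo-2,5,6-trimethyl-4-{[(3R,6E,10E)-3,7,11,15-tetramethylhexadeca-1,6,10,14-tetraen-3-yl]oxy}phenyl acetate
- Conditions: Pd2(dba)3·CHCl3 (2.5 mol %), (R,R)-DACH-phenyl Trost ligand (7.5 mol %), CH2Cl2 (0.05 M), 0 °C to rt; stop as soon as 6 is consumed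
- Reagents that add atoms: none (all atoms come from 4 and 6; CO2 and MeOH are lost)
- Why: This is a Tsuji–Trost asymmetric allylic alkylation with O-attack, a known reaction type applied here to an untested pair of partners.
  - Regiochemistry: ionisation gives the syn-alkyl/anti-methyl π-allyl, and the phenoxide attacks its more substituted, more cationic terminus outer-sphere to give the tertiary ether.
  - Stereochemistry: the two π-faces interconvert by η3–η1–η3 through primary C1 without E/Z scrambling, and the chiral pocket selects the face that gives (R).
  - Precedent within the reaction type: geranyl-type E-carbonates and 2,6-disubstituted o-bromophenols are each known partners.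
  - Chemoselectivity: carbonate ionisation at rt outruns oxidative addition into the hindered, electron-rich C–Br bond. Both ortho positions are blocked, so no Claisen product can form.

**Step 6**
- Reactants: 7
- Product: 8, the B-alkyl-9-BBN adduct, 3-bromo-4-{[(3S,6E,10E)-1-(9-borabicyclo[3.3.1]nonan-9-yl)-3,7,11,15-tetramethylhexadeca-6,10,14-trien-3-yl]oxy}-2,5,6-trimethylphenyl acetate. It is not isolated. The descriptor changes from R to S only because CH2CH2B ranks below the chain; the geometry is unchanged.
- Conditions: 9-BBN dimer (0.6 equiv, i.e. 1.2 equiv B–H), THF, 0 °C to rt, 3 h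
- Reagents that add atoms: 9-BBN, [H]B1C2CCCC1CCC2
- Why: Anti-Markovnikov hydroboration with 9-BBN is roughly 100 times faster at a monosubstituted vinyl than at trisubstituted olefins. Boron ends up γ to oxygen, so no β-elimination is possible, and the hindered aryl acetate is reduced only very slowly.

**Step 7**
- Reactants: 8 (same pot)
- Product: 9, (R)-α-tocotrienyl acetate, (2R)-2,5,7,8-tetramethyl-2-[(3E,7E)-4,8,12-trimethyltrideca-3,7,11-trien-1-yl]chroman-6-yl acetate
- Conditions: dilute to 0.02 M; Pd(OAc)2 (5 mol %), SPhos (10 mol %), K3PO4·H2O (3 equiv), THF, 65 °C, Ar; ethanolamine work-up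
- Reagents that add atoms: none (Br and the 9-BBN unit leave)
- Why: This intramolecular B-alkyl Suzuki–Miyaura coupling forms C4–C4a and closes the six-membered ring.
  - The bulky, electron-rich biaryl phosphine handles the di-ortho-substituted bromide.
  - The stereocentre is a spectator, since no bond to C2 is touched.
  - Any partial acetate loss is harmless because it gives 10 directly.

**Step 8**
- Reactants: 9
- Product: 10, (R)-α-tocotrienol (target)
- Conditions: LiAlH4 (1.5 equiv), THF, 0 °C, 30 min, Ar; Rochelle salt work-up
- Reagents that add atoms: none
- Why: Reductive ester cleavage is fast even for the hindered acetate. It avoids hot aerobic base that would oxidise the chromanol, and isolated olefins and the tertiary ether are inert.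

## Compound list

| No. | Name | SMILES | Role |
|---|---|---|---|
| 1 | trimethylhydroquinone | Cc1cc(O)c(C)c(C)c1O | starting material |
| 2 | trimethylhydroquinone diacetate | CC(=O)Oc1cc(C)c(OC(C)=O)c(C)c1C | intermediate |
| 3 | 4-hydroxy-2,3,6-trimethylphenyl acetate | CC(=O)Oc1c(C)cc(O)c(C)c1C | intermediate |
| 4 | 3-bromo-4-hydroxy-2,5,6-trimethylphenyl acetate | CC(=O)Oc1c(C)c(Br)c(O)c(C)c1C | intermediate |
| 5 | (2E,6E,10E)-geranylgeraniol | CC(C)=CCC/C(C)=C/CC/C(C)=C/CC/C(C)=C/CO | starting material |
| 6 | geranylgeranyl methyl carbonate | CC(C)=CCC/C(C)=C/CC/C(C)=C/CC/C(C)=C/COC(=O)OC | intermediate |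
| 7 | (R)-aryl geranyllinalyl ether | CC(C)=CCC/C(C)=C/CC/C(C)=C/CC[C@](C)(C=C)Oc1c(Br)c(C)c(OC(C)=O)c(C)c1C | intermediate |
| 8 | B-alkyl-9-BBN adduct of 7 | CC(C)=CCC/C(C)=C/CC/C(C)=C/CC[C@](C)(CCB1C2CCCC1CCC2)Oc1c(Br)c(C)c(OC(C)=O)c(C)c1C | intermediate (not isolated) |
| 9 | (R)-α-tocotrienyl acetate | CC(C)=CCC/C(C)=C/CC/C(C)=C/CC[C@]1(C)CCc2c(C)c(OC(C)=O)c(C)c(C)c2O1 | intermediate |
| 10 | (R)-α-tocotrienol | CC(C)=CCC/C(C)=C/CC/C(C)=C/CC[C@]1(C)CCc2c(C)c(O)c(C)c(C)c2O1 | target |

## Step count

- Total steps: 8 (7 flask operations, because steps 6 and 7 run in one pot).
- Longest linear sequence: 7 (steps 1, 2, 3, 5, 6, 7, 8).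

## Three steps most likely to fail

1. **Step 5.** The hindered phenol may favour the linear ether, the ee may be moderate, or Pd may re-ionise the product.
   - Fallback: set the C–O stereocentre by Sharpless epoxidation of 5 with Ti(OiPr)4, D-(−)-DET and TBHP to give the (2R,3R)-epoxide.
   - Convert the epoxy alcohol to the epoxy iodide, then open it reductively with Zn to give (R)-geranyllinalool.
   - Hydroborate with 9-BBN and run an intermolecular Suzuki coupling at the C–Br of the triflate of 4.
   - Close the ring by Pd-catalysed intramolecular aryl C–O coupling of the tertiary alcohol, which retains configuration at C2.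
   - If the only shortfall is ee, polish 9 by preparative chiral SFC.
2. **Step 7.** Oxidative addition into the electron-rich, di-ortho-substituted bromide may be slow, and β-hydride elimination or protodeboronation may compete.
   - Fallback: oxidise 8 with NaBO3 to the primary alcohol and convert it to the iodide.
   - Close the ring with a different nucleophile class, either Zn·LiCl insertion followed by intramolecular Negishi coupling, or Ni/bipyridine/Mn reductive cross-electrophile cyclisation.
3. **Step 2.** Regioselectivity of the mono-deacetylation may be incomplete, or acetyl scrambling may occur.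
   - Fallback: invert the differentiation logic. Acylate the less hindered OH of 1 with PivCl, silylate the hindered OH with TBSOTf, and remove the pivalate with DIBAL.
   - Brominate and carry the TBS ether through steps 5–7, with TBAF as the final deprotection.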